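**Numbering used throughout:** 1–21 as defined in the steps and the compound list; 21 is the target.

## Analysis of the target

The target is a flavone (2-phenyl-4H-chromen-4-one): ring A is the benzo ring, ring C the pyranone and ring B an unsubstituted phenyl group at C2. Ring C carries a methyl enol ether at C3; ring A is oxygenated at C5, C7 and C8 and has its only hydrogen at C6. O5 and O7 are free hydroxyls and O8 carries the (R)-2-methylbutanoyl group, whose α-carbon is the only stereocenter. It has no partner, so only its absolute configuration has to be delivered, most simply from the enantiopure acid. That centre lies α to an ester carbonyl and can be lost by enolization or through a ketene. The ester also sits next to a free, fairly acidic 7-hydroxyl, so base can move the acyl group from O8 to O7 or hydrolyse it, and a ring with free para oxygens at C5 and C8 is open to oxidation to a quinone. The difficulty is therefore not the skeleton but telling three phenolic oxygens apart, above all the neighbours O7 and O8, while the 3-methoxy group is left alone. The plan rests on the fact that C5 and C8 are para-related oxygen-bearing carbons, joined on one side by C6–C7 and on the other by the C4a–C8a bond that ring A shares with ring C. This is the pattern written by a carbene–alkyne–CO benzannulation: C5 as the alkoxy carbon of a carbene, C8 as a carbonyl ligand, C6–C7 as an alkyne and C4a=C8a as the double bond of a finished pyranone, so that O5, O7 and O8 are born in three different states.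

## Retrosynthetic reasoning

**21 back to 20.** The last bonds to be made are two O–H bonds. In 20 the hydroxyls at C5 and C7 are a methyl and an isopropyl ether, both taken off in one treatment with a Lewis acidic boron halide. The methyl ether goes because O5 and the C4 carbonyl clamp the boron in a six-membered chelate, the isopropyl ether because a secondary alkyl aryl ether ionizes readily. The 3-methoxy group is not part of such a chelate and should stay, as should the ester. Ending with an acidic step is deliberate: once O7 is free, the ester must not meet base.

**20 back to 18 and 19.** The acyl–O8 bond is cut. Phenol 18 has a single hydroxyl, so the acylation has no site to choose. Acid 19 brings the stereocenter ready-made, and a carbodiimide coupling with only two mild steps after it gives the centre little chance to epimerize.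

**18 back to 11 and 16 (key disconnection).** C5–C6, C7–C8 and C8–C8a are cut, and C8 is traced to a carbonyl ligand of 11.
- Cutting ring C instead, as flavone chemistry usually does, leaves the hard part untouched: a benzene ring with four different oxygens.
- Cutting ring A turns that problem into the regiochemistry of one annulation. The step builds ring A and three skeletal bonds and delivers O5 as a methyl ether, O7 as an isopropyl ether and O8 as the only free hydroxyl.
- The forward reaction must insert alkyne 16 with its CH terminus toward the carbene carbon, take up CO, and close onto the pyranone CH next to the ring oxygen.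
- The oxygen of the alkyne is carried as an isopropyl ether rather than a trialkylsilyl ether for three reasons. A silyl group on O7 beside a free O8–H can migrate between the two oxygens under the basic acylation and erase the distinction the key step creates. Alkyne 16 comes in one pot from 12 and 13. The isopropyl group leaves in the same operation as the O5 methyl group.
- A secondary alkyl ynol ether is also thermally sturdier than a tertiary alkyl or benzyl one at the temperature of the annulation.

**16 back to 12 and 13.** The O–C(sp) bond is cut. Chloroalkene 12 supplies the two alkyne carbons and alcohol 13 the oxygen substituent; the sequence runs in one flask through 14 and 15.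

**11 back to 7 and 8.** The chromium–carbon double bond and the O–CH3 bond of the carbene are cut. The classical route through an organolithium is closed, because a 4-pyranone metalated at C3 is not a practical reagent and the ring is a Michael acceptor. The polarity is therefore reversed: the metal is made the nucleophile (dianion 9 from 8) and the pyranone the electrophile (acid chloride 7), giving acylchromate 10, which is methylated on oxygen.

**7 back to 6 and 5.** These are functional group changes. The acid chloride comes from acid 6 and the acid from methyl ester 5 by acidic hydrolysis; hydroxide would add to C2 of a 2-unsubstituted 4-pyranone and open it.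

**5 back to 3.** O1–C2 and C2–C3 of the pyranone are cut. C2 is a one-carbon unit at the oxidation level of formic acid. It is placed on the only methylene of 3 that lies between two carbonyls as an aminomethylene group (4), and the enol oxygen of the benzoyl ketone closes the ring with loss of the amine.

**3 back to 1 and 2.** The bond between the methoxy-bearing carbon and the benzoyl carbon is cut, a Claisen acylation of the dianion of 1 by 2. Two bulk chemicals thereby fix every substituent of the later ring C: phenyl at C2, methoxy at C3, the C4 carbonyl, and the carboxyl carbon that becomes C5.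

## Alternatives that were turned down

**Alternative 1:** benzodioxinone acylation.
- Disconnection: C3–C4 and O1–C2 of ring C. Ring A arrives complete as the salicylate acetonide 5,7-bis(benzyloxy)-2,2-dimethyl-8-(triisopropylsilyloxy)-4H-1,3-benzodioxin-4-one (A3), and C2, C3 and ring B as 2-methoxyacetophenone (A2).
- Forward key step: the lithium enolate of A2 attacks the lactone carbonyl of A3, the acetonide collapses, and acid dehydrates the hydroxyaryl diketone to 5,7-bis(benzyloxy)-3-methoxy-8-(triisopropylsilyloxy)flavone (A1).
- For it: every step is conventional carbonyl chemistry, the coupling is convergent, and no stoichiometric transition metal is needed. On precedent it is clearly stronger than the chosen route.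
- Against it: A3 is a benzene with one carbon and four oxygen substituents in three protection states. It must be built oxygen by oxygen in a linear sequence of about six steps, with the C8 oxygen introduced by a late ring oxidation. Its lactone carbonyl is hindered by the ortho benzyloxy group. When the ring opens, the new phenoxide at C8a lies next to the silyl ether on O8, which invites an oxygen-to-oxygen silyl shift at exactly the position that matters. After A1, desilylation, acylation and a double hydrogenolysis still follow.
- Comparison: the chosen route is no shorter overall, but it creates the distinction between O5, O7 and O8 in the bond-forming event rather than by a chain of protections. It pays for this with an annulation that has no direct precedent.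

**Alternative 2:** Friedel–Crafts closure of ring C.
- Disconnection: C4–C4a. The precursor is the aryl enol ether acid (E)-3-{3,5-bis(benzyloxy)-2-[(2R)-2-methylbutanoyloxy]phenoxy}-2-methoxy-3-phenylprop-2-enoic acid (A5), which already carries the ester.
- Forward key step: A5 is activated as a mixed anhydride and acylates the ring carbon ortho to the ether oxygen, closing ring C to 5,7-bis(benzyloxy)-3-methoxy-4-oxo-2-phenyl-4H-chromen-8-yl (2R)-2-methylbutanoate (A4).
- For it: only one hydrogenolysis follows A4, so the end of the route is shorter than the chosen one, and it is metal-free. On those two points it is stronger. The acylation site is strongly activated.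
- Against it: A5 is a tetrasubstituted enol ether whose carboxyl group must be cis to the aryloxy group, and that geometry has to be made and kept under acid. Its phenol precursor is a catechol monoester, in which the acyl group can move between the adjacent oxygens under the basic O-vinylation, so the position of the ester is not secure before ring closure. The remaining ring CH between the two benzyloxy groups is the most nucleophilic carbon and can be acylated intermolecularly by the activating anhydride. The stereocenter and the benzyl ethers also pass through a strongly acidic acylating medium.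
- Comparison: the chosen route keeps the ester out until 18 offers a single hydroxyl, and the stereocenter then meets only a carbodiimide coupling and a cold Lewis acid.

**Alternative 3:** Moore cyclization on a pyranone.
- Disconnection: C4a–C5. C8–C8a is made beforehand by adding 3-methoxy-2-phenyl-4H-pyran-4-one (A8), metalated at C6, to 3-isopropoxycyclobut-3-ene-1,2-dione (A9), giving 4-hydroxy-3-isopropoxy-4-(5-methoxy-4-oxo-6-phenyl-4H-pyran-2-yl)cyclobut-2-en-1-one (A7).
- Forward key step: heating A7 opens the four-membered ring to a dienylketene, whose 6π closure onto the pyranone CH next to the carbonyl gives 5,8-dihydroxy-7-isopropoxy-3-methoxyflavone (A6).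
- For it: this is the closest relative of the chosen plan, with the same dienylketene and the same use of the pyranone double bond, but without chromium. Ring expansion of alkenyl and heteroaryl hydroxycyclobutenones is established, O5 is delivered free so no demethylation is needed, and the route would be shorter. On precedent and step count it is as strong or stronger.
- Against it: A6 is a free hydroquinone with para hydroxyls, the kind of product that normally ends as the quinone on work-up. The ester site would rest only on the hydrogen bond that deactivates O5–H, not on constitution. A7 requires metalation of A8 next to the ring oxygen in a molecule that is itself a Michael acceptor, and A9 takes several steps to make.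
- Comparison: the chosen route gives a para-methoxyphenol, which is harder to oxidize, with exactly one free oxygen. That is what the target's real difficulty asks for.

Key step: step 7

Remark on the chemistry: isopropoxyethyne 16 is treated as not purchasable and is made in step 6; acid 19 is bought as the single (R) enantiomer.

## Route

**Step 1**
Reactants: 1 methyl 4-methoxy-3-oxobutanoate; 2 methyl benzoate
Product: 3 methyl 4-methoxy-3,5-dioxo-5-phenylpentanoate
Conditions: NaH, THF, 0 °C; n-BuLi, −20 °C; 2 (0.5 equiv), −78 → 0 °C; aq. HCl
Reagents that add atoms: none
Why: Claisen acylation of a β-keto ester dianion (Huckin–Weiler): the more reactive γ-carbanion, here the methoxy-bearing carbon, attacks the non-enolizable ester 2; a twofold amount of dianion takes up the proton of the more acidic product.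

**Step 2**
Reactants: 3 methyl 4-methoxy-3,5-dioxo-5-phenylpentanoate
Product: 5 methyl 5-methoxy-4-oxo-6-phenyl-4H-pyran-3-carboxylate, via enaminone 4 (not isolated)
Conditions: Me2NCH(OMe)2, toluene, rt; then AcOH, 60 °C
Reagents that add atoms: N,N-dimethylformamide dimethyl acetal, COC(OC)N(C)C
Why: Aminomethylenation of the only methylene between two carbonyls gives 4; the enol oxygen of the benzoyl ketone then adds to the aminomethylene carbon and dimethylamine leaves (addition–elimination, six-membered ring), the standard 4-pyranone synthesis from 3,5-diketo esters.

**Step 3**
Reactants: 5 methyl 5-methoxy-4-oxo-6-phenyl-4H-pyran-3-carboxylate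
Product: 6 5-methoxy-4-oxo-6-phenyl-4H-pyran-3-carboxylic acid
Conditions: 6 M HCl, AcOH, 90 °C
Reagents that add atoms: water, O
Why: Acid-catalysed ester hydrolysis; acid is used because hydroxide would add to C2 of the 2-unsubstituted pyranone and open the ring, whereas the pyranone and its aryl-like methyl ether tolerate hot dilute acid.

**Step 4**
Reactants: 6 5-methoxy-4-oxo-6-phenyl-4H-pyran-3-carboxylic acid
Product: 7 5-methoxy-4-oxo-6-phenyl-4H-pyran-3-carbonyl chloride
Conditions: (COCl)2 (1.1 equiv), DMF (cat.), CH2Cl2, 0 °C → rt
Reagents that add atoms: oxalyl chloride, O=C(Cl)C(=O)Cl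
Why: Vilsmeier-catalysed conversion of the acid into its chloride; the small excess and low temperature keep the reagent from attacking the pyranone carbonyl oxygen, and the chloride is used crude.

**Step 5**
Reactants: 8 chromium hexacarbonyl Cr(CO)6; 7 5-methoxy-4-oxo-6-phenyl-4H-pyran-3-carbonyl chloride
Product: 11 pentacarbonyl[methoxy(5-methoxy-4-oxo-6-phenyl-4H-pyran-3-yl)carbene]chromium, via dipotassium pentacarbonylchromate 9 (not isolated), via potassium acylchromate 10 (not isolated)
Conditions: 8, KC8 (2.1 equiv), THF, −78 °C → rt; then 7, −78 → 0 °C; then Me3OBF4, CH2Cl2, 0 °C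
Reagents that add atoms: trimethyloxonium tetrafluoroborate, C[O+](C)C.F[B-](F)(F)F
Why: Two-electron reduction of 8 gives dianion 9 with loss of one CO, and 9 displaces chloride at the acyl carbon of 7 to give acylchromate 10; methylation of the acylate oxygen gives the Fischer carbene complex (Semmelhack–Hegedus route from acid chlorides), which avoids a 3-metalated pyranone.

**Step 6**
Reactants: 12 trichloroethylene; 13 propan-2-ol
Product: 16 isopropoxyethyne, via dichlorovinyl ether 14 (not isolated), via lithium isopropoxyacetylide 15 (not isolated)
Conditions: KH, THF, 0 °C; 12, −50 °C → rt; n-BuLi (2.4 equiv), −78 → −40 °C; MeOH, −78 °C; distillation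
Reagents that add atoms: none
Why: Greene ynol ether synthesis: the potassium alkoxide of 13 and 12 give 14 by elimination–addition, n-BuLi removes HCl and exchanges the remaining chlorine to give 15, and protonation gives 16; the volatile product is kept as a distilled hydrocarbon solution whose titre is read by NMR.

**Step 7**
Reactants: 11 pentacarbonyl[methoxy(5-methoxy-4-oxo-6-phenyl-4H-pyran-3-yl)carbene]chromium; 16 isopropoxyethyne
Product: 18 8-hydroxy-7-isopropoxy-3,5-dimethoxyflavone, via tricarbonylchromium complex 17 (not isolated)
Conditions: 16 (2 equiv), THF, 50 °C, sealed tube, Ar; then air, EtOAc, rt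
Reagents that add atoms: none
Why: Proposed new method: heating makes 11 lose one CO ligand (the C4 carbonyl can hold the vacant site as a hemilabile chelate), 16 binds and inserts into the chromium–carbon double bond so that the old carbene carbon (C5, with its methoxy group) is joined to the CH terminus (C6) and the isopropoxy-bearing carbon (C7) becomes the new carbene carbon, and migration of a CO ligand onto C7 forms C7–C8 and a chromium-bound dienylketene. Ring A is closed by a thermal 6π electrocyclization of this ketene, its carbon C8 bonding to the pyranone CH carbon next to the ring oxygen (the future C8a), and the resulting cyclohexadienone tautomerizes to the phenol, first held as the tricarbonylchromium complex 17 and set free by air. The closest known reaction type is the Dötz benzannulation of alkenyl and heteroaryl alkoxycarbene complexes of zerovalent chromium with alkynes; a 4-pyranone as the alkenyl part, closure onto an oxygen-bearing carbon and an ynol ether partner in this combination are not established. No stereocenter is formed. The step needs regioselective insertion: the rule that the substituent of a terminal alkyne ends next to the CO-derived carbon and the polarization of the ynol ether (nucleophilic CH terminus toward the electrophilic carbene carbon, oxygen stabilizing the new carbene) act in the same direction and place O7 ortho to the new hydroxyl. It also needs CO insertion to win over five-membered ring formation and over capture of the vinylcarbene by the C4 carbonyl oxygen, which the alkenyl character of the carbene and THF as donor solvent favour. Only one closure site exists because the pyranone CH next to the ring oxygen is the sole β-position, so O8 emerges as the only free hydroxyl.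

**Step 8**
Reactants: 18 8-hydroxy-7-isopropoxy-3,5-dimethoxyflavone; 19 (R)-2-methylbutanoic acid
Product: 20 7-isopropoxy-3,5-dimethoxy-4-oxo-2-phenyl-4H-chromen-8-yl (2R)-2-methylbutanoate
Conditions: EDC·HCl, DMAP (cat.), CH2Cl2, 0 °C → rt
Reagents that add atoms: none
Why: Steglich esterification of the only hydroxyl; no strong base and no acid chloride are present, so the ketene pathway that would racemize the α-centre of 19 is avoided and the (R) configuration is carried over unchanged.

**Step 9**
Reactants: 20 7-isopropoxy-3,5-dimethoxy-4-oxo-2-phenyl-4H-chromen-8-yl (2R)-2-methylbutanoate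
Product: 21 5,7-dihydroxy-3-methoxy-4-oxo-2-phenyl-4H-chromen-8-yl (2R)-2-methylbutanoate
Conditions: BCl3 (5 equiv), CH2Cl2, −78 → 0 °C; then H2O, 0 °C
Reagents that add atoms: none
Why: Lewis acid ether cleavage: BCl3 removes the 5-methyl group through the six-membered chelate with the C4 carbonyl and the isopropyl group as a secondary alkyl aryl ether, while the unchelated 3-methyl ether and the aryl ester should persist at low temperature; the neutral aqueous quench keeps the acyl group on O8.

## Compound list

1 | methyl 4-methoxy-3-oxobutanoate | COCC(=O)CC(=O)OC | starting material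
2 | methyl benzoate | COC(=O)c1ccccc1 | starting material
3 | methyl 4-methoxy-3,5-dioxo-5-phenylpentanoate | COC(=O)CC(=O)C(OC)C(=O)c1ccccc1 | intermediate
4 | methyl 2-[(dimethylamino)methylidene]-4-methoxy-3,5-dioxo-5-phenylpentanoate (enaminone) | COC(=O)C(=CN(C)C)C(=O)C(OC)C(=O)c1ccccc1 | intermediate
5 | methyl 5-methoxy-4-oxo-6-phenyl-4H-pyran-3-carboxylate | COC(=O)c1coc(-c2ccccc2)c(OC)c1=O | intermediate
6 | 5-methoxy-4-oxo-6-phenyl-4H-pyran-3-carboxylic acid | OC(=O)c1coc(-c2ccccc2)c(OC)c1=O | intermediate
7 | 5-methoxy-4-oxo-6-phenyl-4H-pyran-3-carbonyl chloride | ClC(=O)c1coc(-c2ccccc2)c(OC)c1=O | intermediate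
8 | chromium hexacarbonyl Cr(CO)6 | O=C=[Cr](=C=O)(=C=O)(=C=O)(=C=O)=C=O | starting material
9 | dipotassium pentacarbonylchromate K2Cr(CO)5 | [K+].[K+].O=C=[Cr-2](=C=O)(=C=O)(=C=O)=C=O | intermediate
10 | potassium pentacarbonyl(5-methoxy-4-oxo-6-phenyl-4H-pyran-3-carbonyl)chromate | [K+].O=C(c1coc(-c2ccccc2)c(OC)c1=O)[Cr-](=C=O)(=C=O)(=C=O)(=C=O)=C=O | intermediate
11 | pentacarbonyl[methoxy(5-methoxy-4-oxo-6-phenyl-4H-pyran-3-yl)carbene]chromium | COC(=[Cr](=C=O)(=C=O)(=C=O)(=C=O)=C=O)c1coc(-c2ccccc2)c(OC)c1=O | intermediate
12 | trichloroethylene | ClC=C(Cl)Cl | starting material
13 | propan-2-ol | CC(C)O | starting material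
14 | (E)-1,2-dichloro-1-isopropoxyethene | CC(C)O/C(Cl)=C\Cl | intermediate
15 | lithium isopropoxyacetylide | [Li]C#COC(C)C | intermediate
16 | isopropoxyethyne | C#COC(C)C | intermediate
17 | tricarbonyl(8-hydroxy-7-isopropoxy-3,5-dimethoxyflavone)chromium, metal bound η6 to ring A | COc1cc(OC(C)C)c(O)c2oc(-c3ccccc3)c(OC)c(=O)c12.O=C=[Cr](=C=O)=C=O | intermediate
18 | 8-hydroxy-7-isopropoxy-3,5-dimethoxyflavone | COc1cc(OC(C)C)c(O)c2oc(-c3ccccc3)c(OC)c(=O)c12 | intermediate
19 | (R)-2-methylbutanoic acid | CC[C@@H](C)C(=O)O | starting material
20 | 7-isopropoxy-3,5-dimethoxy-4-oxo-2-phenyl-4H-chromen-8-yl (2R)-2-methylbutanoate | CC[C@@H](C)C(=O)Oc1c(OC(C)C)cc(OC)c2c(=O)c(OC)c(-c3ccccc3)oc12 | intermediate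
21 | 5,7-dihydroxy-3-methoxy-4-oxo-2-phenyl-4H-chromen-8-yl (2R)-2-methylbutanoate | CC[C@@H](C)C(=O)Oc1c(O)cc(O)c2c(=O)c(OC)c(-c3ccccc3)oc12 | target

## Step count and least certain steps

Total: 9 steps. Longest linear sequence: 8 steps (steps 1–5, 7, 8, 9); step 6 is a one-step side branch.

**Step 7 (key step).**
- What may go wrong: the electron-rich ynol ether may be consumed by polar addition or oligomerization before CO is lost. The chromium vinylcarbene may cyclize without CO insertion or be captured by the C4 carbonyl oxygen. The para-methoxyphenol may be over-oxidized to the quinone during demetalation. None of these can be excluded, because this carbene, this closure site and this alkyne type have not been combined before.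
- Fallback (known chemistry, no chromium): it sets out from 19 and comes back to the route at 21. Hoesch acylation of phloroglucinol with methoxyacetonitrile (ZnCl2, HCl, Et2O; then water) gives 2-methoxy-1-(2,4,6-trihydroxyphenyl)ethan-1-one F1. Allan–Robinson condensation with benzoic anhydride and PhCO2Na at 180 °C, then KOH, gives 5,7-dihydroxy-3-methoxyflavone F2. BnBr and K2CO3 alkylate the more acidic 7-hydroxyl to 7-benzyloxy-5-hydroxy-3-methoxyflavone F3. Elbs oxidation (K2S2O8, aq. KOH, pyridine) attacks para to the 5-phenoxide and gives potassium 7-benzyloxy-5-hydroxy-3-methoxy-4-oxo-2-phenyl-4H-chromen-8-yl sulfate F4, which dilute HCl hydrolyses to 7-benzyloxy-5,8-dihydroxy-3-methoxyflavone F5. Coupling with 19 as in step 8 takes the unchelated 8-hydroxyl and gives 7-benzyloxy-5-hydroxy-3-methoxy-4-oxo-2-phenyl-4H-chromen-8-yl (2R)-2-methylbutanoate F6, and hydrogenolysis (H2, Pd/C, EtOAc) gives 21.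

**Step 5.**
- What may go wrong: the strongly reducing and nucleophilic dianion 9 may transfer an electron to the pyranone or add to its C2 position and open the ring, instead of substituting cleanly at the acyl chloride.
- Fallback: it sets out from 6 and comes back at 11. Decarboxylation of 6 (Cu, quinoline, heat) gives 3-methoxy-2-phenyl-4H-pyran-4-one F7. Iodination at the nucleophilic carbon next to the carbonyl (NIS, CF3CO2H, MeCN) gives 5-iodo-3-methoxy-2-phenyl-4H-pyran-4-one F8. Iodine–magnesium exchange with i-PrMgCl·LiCl at −40 °C gives chloro(5-methoxy-4-oxo-6-phenyl-4H-pyran-3-yl)magnesium F9. Addition of F9 to a CO ligand of 8 gives chloromagnesium pentacarbonyl(5-methoxy-4-oxo-6-phenyl-4H-pyran-3-carbonyl)chromate F10, which Me3OBF4 methylates to 11.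

**Step 9.**
- What may go wrong: the 3-methyl ether may be lost through a second, five-membered chelate with the C4 carbonyl, and the ester may be cleaved or may shift to O7 during the Lewis acid treatment or the quench.
- Fallback: it sets out from 18 and comes back at 21. BCl3 is applied to 18, where no ester is at stake, to give 5,7,8-trihydroxy-3-methoxyflavone F11. One equivalent of BnBr with K2CO3 under argon alkylates the most acidic 7-hydroxyl to 7-benzyloxy-5,8-dihydroxy-3-methoxyflavone F5. Acylation with 19 at the unchelated 8-hydroxyl gives the ester F6, and hydrogenolysis (H2, Pd/C) gives 21.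

**Step 1.**
- What may go wrong: proton transfer from the more acidic product to the dianion may stop the acylation short, and self-condensation of 1 may compete.
- Fallback: it sets out from 1 and comes back at 4. Treating 1 with Me2NCH(OMe)2 gives methyl 2-[(dimethylamino)methylidene]-4-methoxy-3-oxobutanoate F12, whose only remaining acidic position is the methoxy-bearing methylene. Its lithium enolate (LiN(SiMe3)2, THF, −78 °C) is C-acylated by benzoyl chloride to give 4, which closes to 5 with acid as in step 2.

## Further compounds

F1 | step 7 | 2-methoxy-1-(2,4,6-trihydroxyphenyl)ethan-1-one | COCC(=O)c1c(O)cc(O)cc1O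
F2 | step 7 | 5,7-dihydroxy-3-methoxyflavone | COc1c(-c2ccccc2)oc2cc(O)cc(O)c2c1=O
F3 | step 7 | 7-benzyloxy-5-hydroxy-3-methoxyflavone | COc1c(-c2ccccc2)oc2cc(OCc3ccccc3)cc(O)c2c1=O
F4 | step 7 | potassium 7-benzyloxy-5-hydroxy-3-methoxy-4-oxo-2-phenyl-4H-chromen-8-yl sulfate | COc1c(-c2ccccc2)oc2c(OS(=O)(=O)[O-])c(OCc3ccccc3)cc(O)c2c1=O.[K+]
F5 | step 7 | 7-benzyloxy-5,8-dihydroxy-3-methoxyflavone | COc1c(-c2ccccc2)oc2c(O)c(OCc3ccccc3)cc(O)c2c1=O
F6 | step 7 | 7-benzyloxy-5-hydroxy-3-methoxy-4-oxo-2-phenyl-4H-chromen-8-yl (2R)-2-methylbutanoate | CC[C@@H](C)C(=O)Oc1c(OCc2ccccc2)cc(O)c2c(=O)c(OC)c(-c3ccccc3)oc12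
F7 | step 5 | 3-methoxy-2-phenyl-4H-pyran-4-one | COc1c(-c2ccccc2)occc1=O
F8 | step 5 | 5-iodo-3-methoxy-2-phenyl-4H-pyran-4-one | COc1c(-c2ccccc2)occ(I)c1=O
F9 | step 5 | chloro(5-methoxy-4-oxo-6-phenyl-4H-pyran-3-yl)magnesium | COc1c(-c2ccccc2)occ([Mg]Cl)c1=O
F10 | step 5 | chloromagnesium pentacarbonyl(5-methoxy-4-oxo-6-phenyl-4H-pyran-3-carbonyl)chromate | Cl[Mg+].O=C(c1coc(-c2ccccc2)c(OC)c1=O)[Cr-](=C=O)(=C=O)(=C=O)(=C=O)=C=O
F11 | step 9 | 5,7,8-trihydroxy-3-methoxyflavone | COc1c(-c2ccccc2)oc2c(O)c(O)cc(O)c2c1=O
F12 | step 1 | methyl 2-[(dimethylamino)methylidene]-4-methoxy-3-oxobutanoate | COCC(=O)C(=CN(C)C)C(=O)OC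
A1 | alternative 1 | 5,7-bis(benzyloxy)-3-methoxy-8-(triisopropylsilyloxy)flavone | COc1c(-c2ccccc2)oc2c(O[Si](C(C)C)(C(C)C)C(C)C)c(OCc3ccccc3)cc(OCc3ccccc3)c2c1=O
A2 | alternative 1 | 2-methoxyacetophenone | COCC(=O)c1ccccc1
A3 | alternative 1 | 5,7-bis(benzyloxy)-2,2-dimethyl-8-(triisopropylsilyloxy)-4H-1,3-benzodioxin-4-one | CC1(C)OC(=O)c2c(OCc3ccccc3)cc(OCc3ccccc3)c(O[Si](C(C)C)(C(C)C)C(C)C)c2O1
A4 | alternative 2 | 5,7-bis(benzyloxy)-3-methoxy-4-oxo-2-phenyl-4H-chromen-8-yl (2R)-2-methylbutanoate | CC[C@@H](C)C(=O)Oc1c(OCc2ccccc2)cc(OCc2ccccc2)c2c(=O)c(OC)c(-c3ccccc3)oc12
A5 | alternative 2 | (E)-3-{3,5-bis(benzyloxy)-2-[(2R)-2-methylbutanoyloxy]phenoxy}-2-methoxy-3-phenylprop-2-enoic acid | CC[C@@H](C)C(=O)Oc1c(OCc2ccccc2)cc(OCc2ccccc2)cc1O/C(c1ccccc1)=C(/OC)C(=O)O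
A6 | alternative 3 | 5,8-dihydroxy-7-isopropoxy-3-methoxyflavone | CC(C)Oc1cc(O)c2c(=O)c(OC)c(-c3ccccc3)oc2c1O
A7 | alternative 3 | 4-hydroxy-3-isopropoxy-4-(5-methoxy-4-oxo-6-phenyl-4H-pyran-2-yl)cyclobut-2-en-1-one | CC(C)OC1=CC(=O)C1(O)c1cc(=O)c(OC)c(-c2ccccc2)o1
A8 | alternative 3 | 3-methoxy-2-phenyl-4H-pyran-4-one | COc1c(-c2ccccc2)occc1=O
A9 | alternative 3 | 3-isopropoxycyclobut-3-ene-1,2-dione | CC(C)OC1=CC(=O)C1=O
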